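Per minute is the unit to hold this question in: what fraction of the charge turns each minute, on average over a run?

| flask | starting material | time |
|---|---|---|
| eta | 0.500 M |  |
| zeta | 0.250 M |  |
| delta | 0.200 M | 32 min |

| run | time / min | [product] / M |
|---|---|---|
| eta run | 1.4 | 0.006 |
| eta run | 4.3 | 0.012 |
| eta run | 8.2 | 0.040 |
| eta run | 13 | 0.058 |
| eta run | 19 | 0.112 |
| eta run | 25 | 0.189 |
| eta run | 32 | 0.259 |
| zeta run | 1.4 | 0.006 |
| zeta run | 4.3 | 0 |
| zeta run | 8.2 | 0.013 |
| zeta run | 13 | 0.026 |
| zeta run | 19 | 0.038 |
| zeta run | 25 | 0.052 |
| zeta run | 32 | 0.082 |

(each reading ± 0.005 M)

- Overall: starting material -> product.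
- Constant volume, constant temperature.
- An order is taken over about fifteen percent of the charge, up and down.

1. order of the initial rate in [starting material], near the charge of the eta run, the rate being that where two percent of its starting material are product (one fixed amount of product, the same in the runs compared)
2. product in the delta run at 32 min, as a share of the starting material charged

What does the zeta run give? Take the natural logarithm of its charge over charge minus product at the last reading, divide by the time, and you get 0.0124 min⁻¹. That is the mean specific rate, an apparent first-order rate constant: the steady fraction per minute that carries a charge to that reading.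

And the eta run? It gives 0.0228 min⁻¹, higher than zeta's, so this mean changes with the charge.

Is a steady curve true? No. At 19 min in the zeta run it puts 0.0526 M against a reading of 0.038 M, which is too high by 2.91 standard deviations.

Then why use it? The delta question stands at 32 min, the time of both last readings, and there each mean curve passes through its reading by construction.

Where is it weak? In the charge. I run a straight line through the two means down to 0.200 M, which gives 0.0103 min⁻¹ and 28.2% of the delta charge. Two points cannot test a line. The scatter of zeta's last reading moves zeta's mean by 9.30 × 10⁻⁴ min⁻¹, and my share by about 2.6 percentage points. I commit to no order of my own: the mean spans a whole run, and the order is asked at one fixed product.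

The forecast says 30% (24% to 35%), above mine, and an order of 1.1 (0.7 to 1.6). Its ground: “That points to autocatalysis or an intermediate, on top of a slow direct route.”

The simulation gives an order of 1.0 and 29.2% in the delta run at 32 min, from this scheme:

    2 starting material ⇌ intermediate + starting material (0.2970 L mol⁻¹ min⁻¹, 0.8640 L mol⁻¹ min⁻¹)
    intermediate → product (0.01842 min⁻¹)
    starting material → product (0.003858 min⁻¹)
    starting material + product → 2 product (0.1980 L mol⁻¹ min⁻¹)

At the fixed product of the question, the zeta run's rate is 0.49 of the eta run's. The delta run's mean specific rate comes to 0.0108 min⁻¹, against my 0.0103 min⁻¹. Taken on to half the charge in the zeta run, the mean of 0.0124 min⁻¹ gives 55.8 min, later than the 45.1 min at which the zeta run reached it.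

(The readings are simulated from invented constants, noise included.)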